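**Plan**

- The retrosynthesis first cuts the depside ester C(=O)–O bond between ring A and ring B, then ring B at C1–C2 and C5–C6, and ring A at the benzylic CH2–CH2 bond of the heptyl chain.
- Ring B has its C1 carboxyl between C2–OMe and C6–pentyl, with oxygen at C4. C1 and C6 (with carboxyl and pentyl) therefore map onto an oct-2-ynoate, and C2–C5 onto a 1,1-dimethoxy-3-silyloxybutadiene.
- Forward, the diene is made in three steps from acetyl chloride and 1,1-dichloroethene and the ynoate by benzylation. Their cycloaddition and aromatisation build ring B with 2-OMe and 4-OH already differentiated.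
- Ring A is bought as methyl orsellinate and elaborated by 4-O-methylation, 2-O-benzylation, lateral hexylation and saponification.
- The halves are joined by acylating the ring B 4-hydroxyl with the ring A acid chloride, and one hydrogenolysis frees the acid and the phenol.
- The target has no stereocentre, so only regiochemistry (in the cycloaddition and in the O-alkylations) has to be controlled.

Key step: step 5

Remark: the target is achiral and has no stereogenic double bond, so no SMILES below carries stereo descriptors. Simple alkylating, silylating and basic reagents are given on the reagent lines and are not numbered.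

**Route**

Step 1
Reactants: 1 acetyl chloride; 2 1,1-dichloroethene
Product: 4 4,4-dichlorobut-3-en-2-one, via trichloro ketone 3 (not isolated)
Conditions: AlCl3 (1.1 equiv), CH2Cl2, 0 °C to rt; ice/aq. HCl quench; steam distillation
Reagents that add atoms: none
Why: Friedel–Crafts-type (Kondakov) acylation of the alkene puts the acylium ion on the CH2 carbon and chloride on the dichlorocarbenium carbon, and the resulting 4,4,4-trichlorobutan-2-one should lose HCl by E1cB elimination on steam distillation to give the conjugated dichlorovinyl ketone.

Step 2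
Reactants: 4 4,4-dichlorobut-3-en-2-one
Product: 5 4,4-dimethoxybut-3-en-2-one
Conditions: NaOMe (2.1 equiv), MeOH, −10 °C to rt
Reagents that add atoms: sodium methoxide, [Na+].[O-]C
Why: two successive addition–elimination events (vinylic nucleophilic substitution) at the β-carbon of the β,β-dichloro enone, which behaves as a vinylogous acid chloride, should replace both chlorides by methoxide.

Step 3
Reactants: 5 4,4-dimethoxybut-3-en-2-one
Product: 7 1,1-dimethoxy-3-(trimethylsilyloxy)buta-1,3-diene, via lithium dienolate 6 (not isolated)
Conditions: LDA (1.05 equiv), THF, −78 °C; then Me3SiCl, −78 °C to rt; non-aqueous work-up, distillation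
Reagents that add atoms: chlorotrimethylsilane, C[Si](C)(C)Cl
Why: the methyl group is the only enolisable position, so kinetic deprotonation gives the cross-conjugated lithium dienolate and the hard silicon electrophile traps it on oxygen (silyl enol ether formation).

Step 4
Reactants: 8 oct-2-ynoic acid
Product: 9 benzyl oct-2-ynoate
Conditions: BnBr (1.1 equiv), K2CO3, DMF, rt
Reagents that add atoms: benzyl bromide, BrCc1ccccc1
Why: SN2 O-alkylation of the carboxylate by the benzylic bromide installs an ester that tolerates the cycloaddition and is removed at the end by hydrogenolysis.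

Step 5
Reactants: 7 1,1-dimethoxy-3-(trimethylsilyloxy)buta-1,3-diene; 9 benzyl oct-2-ynoate
Product: 12 benzyl 4-hydroxy-2-methoxy-6-pentylbenzoate, via cyclohexadiene cycloadduct 10 (not isolated), via aryl silyl ether 11 (not isolated)
Conditions: 7 (2.5 equiv), neat, sealed tube, 140 °C; then 1 M HCl, THF, rt
Reagents that add atoms: none
Why: The thermal Diels–Alder reaction of the electron-rich ketene-acetal diene 7 with the electron-poor alkyne 9 is concerted but asynchronous, the CH2 terminus (C4 of the diene, largest HOMO coefficient) bonding to the pentyl-bearing β-carbon and the ketene-acetal carbon (C1) to the α-carbon, so that ring B bonds C5–C6 and C1–C2 form in one operation. The closest known reaction type is the cycloaddition of 1-alkoxy-3-silyloxybutadienes with alk-2-ynoates to give resorcylates, in which alkyl-substituted ynoates need prolonged heating without solvent. Ring B is closed by intermolecular (4+2) cycloaddition to cyclohexa-1,4-diene 10, which should lose methanol from the ketal carbon and the doubly allylic CH2 (1,4-elimination driven by aromatisation) to give 11, and dilute acid then cleaves the O–Si bond. No stereocentre is created, since 10 has none and the ring ends up aromatic. Only regioselectivity is needed, and it is secured by the matched polarisation: the 3-silyloxy and 1,1-dimethoxy groups both raise the coefficient at C4 of the diene and the ester makes the β-carbon of 9 the electrophilic end, so the product carries 2-OMe and 4-OH already differentiated. The benzyl ester should be inert to the heat and to the mild acid.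

Step 6
Reactants: 13 methyl orsellinate
Product: 14 methyl 2-hydroxy-4-methoxy-6-methylbenzoate
Conditions: MeI (1.05 equiv), K2CO3 (1.1 equiv), acetone, rt to 40 °C
Reagents that add atoms: iodomethane, CI
Why: Williamson etherification should be selective for the 4-hydroxyl because the 2-hydroxyl is held in a hydrogen bond to the ester carbonyl and is less acidic and less nucleophilic.

Step 7
Reactants: 14 methyl 2-hydroxy-4-methoxy-6-methylbenzoate
Product: 15 methyl 2-(benzyloxy)-4-methoxy-6-methylbenzoate
Conditions: BnBr (1.3 equiv), K2CO3, DMF, 70 °C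
Reagents that add atoms: benzyl bromide, BrCc1ccccc1
Why: Williamson etherification of the remaining chelated phenol under more forcing conditions masks it as a benzyl ether that tolerates LDA, hydroxide and acid chloride formation.

Step 8
Reactants: 15 methyl 2-(benzyloxy)-4-methoxy-6-methylbenzoate; 16 1-iodohexane
Product: 18 methyl 2-(benzyloxy)-6-heptyl-4-methoxybenzoate, via benzylic lithium species 17 (not isolated)
Conditions: LDA (1.15 equiv), THF, −78 °C; then 16 (1.5 equiv), DMPU, −78 to 0 °C
Reagents that add atoms: none
Why: lateral lithiation of the ortho-toluate (benzylic deprotonation stabilised as an extended ester enolate) followed by SN2 alkylation with the primary iodide extends the methyl group to heptyl, the di-ortho-substituted ester being too hindered for attack by the amide base.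

Step 9
Reactants: 18 methyl 2-(benzyloxy)-6-heptyl-4-methoxybenzoate
Product: 20 2-(benzyloxy)-6-heptyl-4-methoxybenzoic acid, via potassium carboxylate 19 (not isolated)
Conditions: KOH (10 equiv), DMSO/H2O 4:1, 90 °C; then 1 M HCl to pH 2
Reagents that add atoms: potassium hydroxide, [K+].[OH-]
Why: saponification (BAc2) of the di-ortho-substituted ester needs poorly solvated hydroxide in aqueous DMSO, conditions that leave the benzyl and methyl aryl ethers untouched.

Step 10
Reactants: 20 2-(benzyloxy)-6-heptyl-4-methoxybenzoic acid; 12 benzyl 4-hydroxy-2-methoxy-6-pentylbenzoate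
Product: 22 benzyl 4-{[2-(benzyloxy)-6-heptyl-4-methoxybenzoyl]oxy}-2-methoxy-6-pentylbenzoate, via acid chloride 21 (not isolated)
Conditions: (COCl)2 (1.5 equiv), DMF (cat.), CH2Cl2, 0 °C to rt, evaporate; then 12 (1.0 equiv), Et3N (2 equiv), DMAP (0.2 equiv), CH2Cl2, 0 °C to rt
Reagents that add atoms: none
Why: the Vilsmeier-type chloroiminium catalyst converts the acid into its chloride, and DMAP-catalysed acyl transfer (Einhorn/Steglich-type acylation) to the unhindered 4-hydroxyl of 12, the only nucleophile present, should form the depside ester.

Step 11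
Reactants: 22 benzyl 4-{[2-(benzyloxy)-6-heptyl-4-methoxybenzoyl]oxy}-2-methoxy-6-pentylbenzoate
Product: 23 4-[(2-heptyl-6-hydroxy-4-methoxybenzoyl)oxy]-2-methoxy-6-pentylbenzoic acid
Conditions: H2 (1 atm), 10% Pd/C, EtOAc, rt
Reagents that add atoms: none
Why: catalytic hydrogenolysis cleaves both benzylic C–O bonds (ester and aryl ether) while the aryl ester linkage and the methyl ethers are inert, so the carboxylic acid and the phenol are released in one operation.

**Compound list**

1 | acetyl chloride | CC(=O)Cl | starting material
2 | 1,1-dichloroethene | C=C(Cl)Cl | starting material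
3 | 4,4,4-trichlorobutan-2-one | CC(=O)CC(Cl)(Cl)Cl | intermediate
4 | 4,4-dichlorobut-3-en-2-one | CC(=O)C=C(Cl)Cl | intermediate
5 | 4,4-dimethoxybut-3-en-2-one | CC(=O)C=C(OC)OC | intermediate
6 | lithium 4,4-dimethoxybuta-1,3-dien-2-olate | [Li+].[O-]C(=C)C=C(OC)OC | intermediate
7 | 1,1-dimethoxy-3-(trimethylsilyloxy)buta-1,3-diene | C=C(O[Si](C)(C)C)C=C(OC)OC | intermediate
8 | oct-2-ynoic acid | CCCCCC#CC(=O)O | starting material
9 | benzyl oct-2-ynoate | CCCCCC#CC(=O)OCc1ccccc1 | intermediate
10 | benzyl 6,6-dimethoxy-2-pentyl-4-(trimethylsilyloxy)cyclohexa-1,4-diene-1-carboxylate | CCCCCC1=C(C(=O)OCc2ccccc2)C(OC)(OC)C=C(O[Si](C)(C)C)C1 | intermediate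
11 | benzyl 2-methoxy-6-pentyl-4-(trimethylsilyloxy)benzoate | CCCCCc1cc(O[Si](C)(C)C)cc(OC)c1C(=O)OCc1ccccc1 | intermediate
12 | benzyl 4-hydroxy-2-methoxy-6-pentylbenzoate | CCCCCc1cc(O)cc(OC)c1C(=O)OCc1ccccc1 | intermediate
13 | methyl orsellinate (methyl 2,4-dihydroxy-6-methylbenzoate) | COC(=O)c1c(C)cc(O)cc1O | starting material
14 | methyl 2-hydroxy-4-methoxy-6-methylbenzoate | COC(=O)c1c(C)cc(OC)cc1O | intermediate
15 | methyl 2-(benzyloxy)-4-methoxy-6-methylbenzoate | COC(=O)c1c(C)cc(OC)cc1OCc1ccccc1 | intermediate
16 | 1-iodohexane | CCCCCCI | starting material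
17 | methyl 2-(benzyloxy)-6-(lithiomethyl)-4-methoxybenzoate | COC(=O)c1c(C[Li])cc(OC)cc1OCc1ccccc1 | intermediate
18 | methyl 2-(benzyloxy)-6-heptyl-4-methoxybenzoate | CCCCCCCc1cc(OC)cc(OCc2ccccc2)c1C(=O)OC | intermediate
19 | potassium 2-(benzyloxy)-6-heptyl-4-methoxybenzoate | CCCCCCCc1cc(OC)cc(OCc2ccccc2)c1C(=O)[O-].[K+] | intermediate
20 | 2-(benzyloxy)-6-heptyl-4-methoxybenzoic acid | CCCCCCCc1cc(OC)cc(OCc2ccccc2)c1C(=O)O | intermediate
21 | 2-(benzyloxy)-6-heptyl-4-methoxybenzoyl chloride | CCCCCCCc1cc(OC)cc(OCc2ccccc2)c1C(=O)Cl | intermediate
22 | benzyl 4-{[2-(benzyloxy)-6-heptyl-4-methoxybenzoyl]oxy}-2-methoxy-6-pentylbenzoate | CCCCCCCc1cc(OC)cc(OCc2ccccc2)c1C(=O)Oc1cc(CCCCC)c(C(=O)OCc2ccccc2)c(OC)c1 | intermediate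
23 | 4-[(2-heptyl-6-hydroxy-4-methoxybenzoyl)oxy]-2-methoxy-6-pentylbenzoic acid (CNP0341430.0) | CCCCCCCc1cc(OC)cc(O)c1C(=O)Oc1cc(CCCCC)c(C(=O)O)c(OC)c1 | target

**Count**

Total steps: 11. Longest linear sequence: 6 steps (steps 1, 2, 3, 5, 10, 11; the ring A branch, steps 6 to 11, is equally long).

**Steps most likely to fail**

Step 5. The cycloaddition of the weakly activated, alkyl-substituted ynoate may be so slow that thermal decomposition, silyl migration or adventitious hydrolysis of the diene outruns it, or aromatisation may stall at the ketal stage. The fallback builds ring B without a cycloaddition, sets out from methyl orsellinate 13 and comes back at 12. Chloromethyl methyl ether and iPr2NEt in CH2Cl2 would protect the unchelated 4-hydroxyl to give methyl 2-hydroxy-4-(methoxymethoxy)-6-methylbenzoate F1. Iodomethane and K2CO3 in DMF at 60 °C would then methylate the 2-hydroxyl to give methyl 2-methoxy-4-(methoxymethoxy)-6-methylbenzoate F2. Lateral lithiation with LDA in THF at −78 °C and alkylation with 1-iodobutane should give methyl 2-methoxy-4-(methoxymethoxy)-6-pentylbenzoate F3. KOH in aqueous DMSO at 90 °C would give 2-methoxy-4-(methoxymethoxy)-6-pentylbenzoic acid F4, and benzyl bromide with K2CO3 in DMF benzyl 2-methoxy-4-(methoxymethoxy)-6-pentylbenzoate F5. Aqueous HCl in THF would finally remove the acetal to give 12.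

Step 8. The lithiated toluate may add to the ester of unreacted 15 (Claisen-type self-condensation), alkylation by the unactivated iodide may be incomplete, or the benzyl ether may be deprotonated and rearrange. The fallback sets out from 15 and comes back at 20, replacing steps 8 and 9. The ester would be saponified first (KOH, aqueous DMSO, 90 °C) to 2-(benzyloxy)-4-methoxy-6-methylbenzoic acid F6, whose carboxylate cannot act as an electrophile. Its dianion, formed with LDA (2.2 equiv) in THF at −78 to 0 °C, would be alkylated at the benzylic carbon with 1-iodohexane 16, and acidification should give 20 directly.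

Step 10. Acyl transfer from the doubly ortho-substituted aroyl chloride may be slow, so that hydrolysis back to the acid, symmetrical anhydride formation or chloride-induced loss of the ortho benzyl ether competes. The fallback sets out from acid 20 (with phenol 12) and comes back at 22. The two would be condensed directly with trifluoroacetic anhydride in dry toluene at rt. The mixed anhydride 2-(benzyloxy)-6-heptyl-4-methoxybenzoic trifluoroacetic anhydride F7 should ionise readily to the hindered acylium ion, which the phenol traps under acidic rather than basic conditions.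

Further compounds
F1 | step 5 | methyl 2-hydroxy-4-(methoxymethoxy)-6-methylbenzoate | COCOc1cc(C)c(C(=O)OC)c(O)c1
F2 | step 5 | methyl 2-methoxy-4-(methoxymethoxy)-6-methylbenzoate | COCOc1cc(C)c(C(=O)OC)c(OC)c1
F3 | step 5 | methyl 2-methoxy-4-(methoxymethoxy)-6-pentylbenzoate | CCCCCc1cc(OCOC)cc(OC)c1C(=O)OC
F4 | step 5 | 2-methoxy-4-(methoxymethoxy)-6-pentylbenzoic acid | CCCCCc1cc(OCOC)cc(OC)c1C(=O)O
F5 | step 5 | benzyl 2-methoxy-4-(methoxymethoxy)-6-pentylbenzoate | CCCCCc1cc(OCOC)cc(OC)c1C(=O)OCc1ccccc1
F6 | step 8 | 2-(benzyloxy)-4-methoxy-6-methylbenzoic acid | Cc1cc(OC)cc(OCc2ccccc2)c1C(=O)O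
F7 | step 10 | 2-(benzyloxy)-6-heptyl-4-methoxybenzoic trifluoroacetic anhydride | CCCCCCCc1cc(OC)cc(OCc2ccccc2)c1C(=O)OC(=O)C(F)(F)F
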